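The target forms only where two intermediates meet, and neither of them is in the flask at the start.

| flask | substrate | partner | temperature | remark | time |
|---|---|---|---|---|---|
| spring | 0.13 M | 0.24 M | 30 °C | run made earlier |  |
| summer | 0.30 M | 0.24 M | 42 °C | run made earlier |  |
| dusk | 0.20 M | 0.12 M | 30 °C | run made earlier |  |
| teal | 0.20 M | 0.240 M | 35 °C |  | 20 min |
| blue | 0.20 M | 0.240 M |  | at 35 °C until 15 min, from then on at 50 °C | 20 min |
| ochre | 0.20 M | 0.240 M | 50 °C |  | 20 min |

| run | time / min | target / % |
|---|---|---|
| spring | 2.00 | 0.4 |
| spring | 6.00 | 0 |
| spring | 10.0 | 0 |
| spring | 15.0 | 0.9 |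
| summer | 1.33 | 0 |
| summer | 3.00 | 0 |
| summer | 6.00 | 0.8 |
| summer | 15.0 | 3.4 |
| dusk | 1.33 | 0.5 |
| dusk | 3.00 | 0.4 |
| dusk | 6.00 | 0.3 |
| dusk | 15.0 | 0 |

(each reading ± 0.3 percentage points)

- for target the idle adduct is counted in
- reactions considered so far: substrate <-> open intermediate; partner -> second intermediate; open intermediate + second intermediate -> target; 2 second intermediate -> homo product; substrate -> decomposition product; partner + target <-> idle adduct

1. the flask that comes out highest in amount of target, in percent of the substrate charged, or "all alike" when all lie within 1.5 percentage points (teal / blue / ochre / all alike)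
2. target at the end, in percent of the substrate charged, teal
3. target at the end, in percent of the substrate charged, blue
4. target at the end, in percent of the substrate charged, ochre

1. First instants. Substrate opens and partner converts, both at nearly constant rates. So each intermediate grows in step with time, the open one with the substrate charge and the second one with the partner charge.

2. Middle. Coupling runs at the product of the two pools, so target grows with the cube of time. In percent of substrate charged, the substrate cancels and the partner charge stays. Summer's 3.4 % at 15.0 min puts that cube line at the whole charge by 46.3 min. This time is the lag time, and target is then the cube of time over lag time. The exponent comes from the scheme, not the readings: summer at 6.00 min reads 0.8 % where the cube gives 0.218 %, with a scatter of 0.3 percentage points.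

3. Temperature. Spring holds the same partner charge as summer, and its 0.9 % at 15.0 min gives a lag time of 72.1 min at 30 °C. This rests on a near-noise reading, and dusk's 0 % at 15.0 min gives no lag time. Interpolating the logarithm of the lag time gives 60.0 min at 35 °C and 34.5 min at 50 °C.

4. Clock. Each minute advances a clock by one over the lag time at that moment, and target is the cube of the clock. Blue's clock stands at 0.395 at the end.

5. End. The cube holds while substrate and partner stay near their charges, and it stands high once they are drawn down. This reckoning gives teal 3.71 %, blue 6.18 % and ochre 19.5 %.

The forecast gives teal 2.3 %, blue 5 % and ochre 13 %, and names ochre highest, on a lag “as expected when two intermediates must build up before coupling”. At ochre the reckoning here is higher than the forecast.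

The flasks give teal 1.10 %, blue 4.30 % and ochre 20.1 %, so ochre is highest.

    substrate ⇌ open intermediate (K = 22.0, k = 0.0514 min⁻¹, Ea = 105 kJ mol⁻¹, ΔH = −4.00 kJ mol⁻¹)
    partner → second intermediate (k = 0.243 min⁻¹, Ea = 92.0 kJ mol⁻¹)
    open intermediate + second intermediate → target (k = 0.264 L mol⁻¹ min⁻¹, Ea = 66.0 kJ mol⁻¹)
    2 second intermediate → homo product (k = 0.132 L mol⁻¹ min⁻¹, Ea = 65.0 kJ mol⁻¹)
    substrate → decomposition product (k = 5.21 × 10⁻⁵ min⁻¹, Ea = 119 kJ mol⁻¹)
    partner + target ⇌ idle adduct, settled at all times (K = 86.2 L mol⁻¹, ΔH = −12.0 kJ mol⁻¹)
    (constants at 50 °C)

Read back, ochre's lag time is 34.1 min, near the 34.5 min reckoned and shorter than summer's 46.3 min. The neighbour flask holds 0.60 M of partner in place of 0.240 M. The cube scales with partner charge only while partner stays near that charge. On that line the neighbour's lag time is 25.2 min and its target 50.3 %. The neighbour reads 30.8 % at 20.0 min, lower than that line, with 0.944 % of its partner left.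

The earlier runs and the new flask were computed from invented constants; scatter was added.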